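## Structural features

The target is a germacra-1(10),4,11(13)-trien-12,6-olide. Its ten-membered carbocycle (C1–C10) holds a ring-cis trisubstituted alkene at C1=C10 (methyl C14 on C10) and a ring-trans trisubstituted alkene at C4=C5 (hydroxymethyl C15 on C4), so the two together form a cis,trans-cyclodeca-1,5-diene. An α-methylene-γ-butyrolactone (C11=C13, C12) is trans-fused across C6–C7, and C8 carries the ester of (S)-3-hydroxy-2-methylpropanoic acid. C6 (R), C7 (R) and C8 (S) are contiguous: O6 and O8 lie on the face of H7, C11 on the other face; the fourth stereocentre sits in the side chain, away from the ring. Fragile elements are the exocyclic enoate (Michael acceptor, base-labile), the 1,5-diene (Cope rearrangement on heating, transannular cyclisation in acid), the lactone next to a C8 oxygen (it can migrate to O8 once that hydroxyl is free) and the β-hydroxy ester of the side chain. The real difficulty is the strained medium ring with two defined alkene geometries next to three stereocentres, not the stereocentres themselves. The key step uses the fact that C1, C10, C5 and C4 can be the four carbons of the central cyclobutane of a cis-anti-cis tricyclo[4.4.0.0(2,5)]decane, whose thermal opening releases exactly this 1,5-diene. It also uses a second feature: in the ring-trans C4=C5 alkene, C15 and O6 are cis, so a γ-lactone between O6 and C15 in the tricycle decides which of the two new double bonds becomes the trans one.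

## Logic of the disconnections

**37 to 36.** Cut the two O–Si bonds (C15–O and the side-chain O). Both primary hydroxyls must be masked while C8 is acylated. The forward step must remove two silyl groups without touching the enoate, the ester or the diene, which calls for buffered acidic fluoride.

**36 to 31 and 34.** Cut the C8–O acyl bond. This makes the route convergent and takes the side-chain stereocentre from the chiral pool. The forward step must acylate a hindered secondary alcohol without lactone migration to O8 and without epimerising the α-centre of 34.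

**31 to 30 to 26.** Cut the C8 O–Si bond, then the C11=C13 bond. The Michael acceptor is installed late, on a lactone whose only acidic C–H is at C11. This requires different silyl groups on C8 and C15 (secondary TBS, primary TBDPS), so that C8 can be unmasked alone.

**26 to 25 to 24.** Lower C12 from lactone to lactol, then cut the O6–C12 bond to leave a dimethyl acetal. C12 must be inert to the hydride that produces C15–OH and the C6–OH, and an acetal is. The forward steps need only mild aqueous acid and a neutral lactol oxidation; C8–O stays silylated so that only the 6,12-lactol can form.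

**24 to 23 to 22.** Cut the C15 O–Si bond, then convert the C6–OH/C15–OH pair back to a lactone between O6 and C15. That lactone is what the key step delivers. The forward step is an exhaustive 1,2-reduction of a butenolide to a (Z)-ene-1,4-diol.

**22 to 21 (key).** In the retrosynthetic direction the C1=C10 and C4=C5 π bonds are exchanged for the σ bonds C5–C10 and C1–C4. The medium ring with its two alkene geometries becomes a rigid tricycle of two four-membered rings and one six-membered ring. The forward step must cleave the right pair of cyclobutane bonds, place the trans bond at C4=C5, and stop before a Cope rearrangement. The O6–C15 lactone that spans C4–C5 is there to secure the second point.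

**21 to 19.** Cut the O6–C15 lactone bond and the C6–H bond. 19 is the direct (2+2) adduct. The forward step needs hydride delivery to C6 from the face away from C4; lactonisation then removes any ambiguity about the C6 configuration.

**19 to 15 and 18.** Cut C4–C5 and C1–C10. Two simple rings result, and 15 already carries C7 and C8 of the target. The forward step must be head-to-head and cis-anti-cis, and the cyclobutane must end up on the enone face that carries the C8 oxygen.

**15 to 14.** Cut C5=C10 (ring-closing metathesis). The ring becomes an acyclic dienone; the forward step must close a trisubstituted enone.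

**14 to 12 to 11 to 10.** Cut C5–C6 (vinyl addition to a Weinreb amide), the C8 O–Si bond, and the C6–N bond back to the auxiliary imide. These are standard operations; the only demand is that the acetal and the β-oxygen survive.

**10 to 5 and 7.** Cut C7–C8. One auxiliary-controlled aldol sets both ring stereocentres in the syn relation that becomes 7,8-trans in the ring. The forward step must use a β,γ-unsaturated aldehyde without letting its double bond move into conjugation.

**Remaining cuts.** 5 comes from 2 and 3 by N-acylation, and 2 from 1 by saponification. 7 comes from 6 by oxidation. 18 comes from 17 by O-methylation, and 17 from 16 by dehydrobromination. 34 comes from 33 by saponification, and 33 from 32 by silylation. All end at commercial materials.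

## Other disconnections considered

Alternative 1: The cut is C7–C11. The lactone carbons sit as a phosphonoacetate on O6 in the epoxide A1, and base lets the stabilised carbanion open the 7,8-epoxide at C7 with inversion to give A2.
- In its favour: one step forms C7–C11, closes the lactone in the trans-fused sense (the tethered nucleophile has to enter anti to the epoxide oxygen), frees the C8 hydroxyl for the final acylation, and leaves a phosphonate that a Horner–Wadsworth–Emmons methylenation would turn into the exocyclic alkene without enolate chemistry on a finished lactone.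
- Against it here: it presupposes A1, that is, the ten-membered cis,trans-diene with C6, C7 and C8 already set and a third ring alkene epoxidised selectively. The medium ring and its alkene geometries remain unsolved. The 5-exo opening at C7 would also compete with attack at C8, with loss of the allylic C6 ester and with transannular opening of the epoxide by C4=C5.
- Comparison: in the end game this alternative is the better plan (methylenation and the free C8–OH are built in, and one silyl differentiation is saved). In stereochemical clarity it is the equal (SN2 inversion against an aldol). In ring construction the chosen plan is stronger, because ring and both alkene geometries come from one thermal step on a rigid precursor.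

Alternative 2: The cut is C6–C7. A [2,3]-Wittig rearrangement of the 13-membered diallyl ether A3, lithiated at C6, would contract the ring to the carbocycle A4.
- In its favour: one step makes the C6–C7 bond, both of its stereocentres (by transfer from the C7=C11 geometry), the free C6 hydroxyl and the C11=C13 methylene. Oxidation of C12 would then give the α-methylene lactone directly.
- Against it here: the 13-membered ether with three defined trisubstituted alkenes has to be made first. Lithiation could occur at C13 as well as at C6, and [1,2]-shift competes. The relation of the new C6/C7 pair to the existing C8 centre depends on the transition-state conformation of a large ring. The C8 acetal-type protecting group would need acid for removal next to the diene.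
- Comparison: it is the equal or the better of the chosen plan in what it creates per step at C6, C7 and C11=C13. It is weaker in the predictability of regio- and stereocontrol and in the effort needed to reach its macrocyclic precursor; the chosen plan builds its precursor from two small rings and fixes C7/C8 by an aldol before any ring exists.

Alternative 3: The cut is C7–C8. Divalent samarium (SmI2) would reduce the C8 aldehyde of the open-chain butenolide A5 to a ketyl that adds to C7 and closes the ten-membered ring, giving A6.
- In its favour: the precursor is a linear chain assembled by standard olefinations, the lactone is present from the start, addition anti to the C6 substituent would give the trans-fused lactone, and the C8 hydroxyl is freed for esterification in the same step under mild conditions.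
- Against it here: a ten-membered ring is closed end to end, so pinacol coupling and simple reduction of aldehyde or butenolide compete. The configuration at C8 is not controlled by anything but ring conformation. The β,γ-unsaturated aldehyde of A5 is prone to move its double bond into conjugation. The methylene still has to be added afterwards with the C8 hydroxyl protected.
- Comparison: in step count and protecting-group economy this alternative is the better plan, and it is the equal in building the ring together with two stereocentres. It is weaker in the reliability of the ring closure and of the C8 configuration; in the chosen plan C7 and C8 are fixed before the ring is formed.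

Key step: step 13

Remarks and assumptions (chemistry):
- Germacrane numbering is used for all ring compounds. α means the face of the ring that carries H7; the target is then the 12,6α-olide with an 8α-acyloxy group and C11 on the β face. TBSO = tert-butyldimethylsilyloxy, TBDPSO = tert-butyldiphenylsilyloxy.
- Assumption: the photocycloaddition delivers both cis-anti-cis facial isomers; the route carries on the one whose cyclobutane lies on the face of the C8 silyloxy group (anti to the C7 side chain).
- A chair-like 1,4-diyl model of the ring opening says that the two facial isomers cannot be expected to give the same double-bond geometry: whichever of C5–C6 and C10–C9 is equatorial on the diyl becomes part of the trans alkene. A keto ester alone does not fix this choice. The C6 ketone of the direct photoadduct 19 is therefore reduced and tied to C15 as a γ-lactone (21) before the thermolysis. This also removes a β-silyloxy ketone and an epimerisable C7 from the hot zone.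
- C8 and C15 carry different silyl groups (TBS and TBDPS), because C8 has to be unmasked while C15 stays protected.

## Steps

Step 1
Reactants: 1 methyl 4,4-dimethoxybutanoate
Product: 2 4,4-dimethoxybutanoic acid
Conditions: LiOH·H2O, THF/H2O (3:1), 0 °C → rt; cold 1 M HCl to pH 4, EtOAc
Reagents that add atoms: lithium hydroxide, [Li+].[OH-]
Why: Saponification of an unhindered methyl ester; the dimethyl acetal is inert to base and should survive a brief cold acidification to about pH 4.

Step 2
Reactants: 2 4,4-dimethoxybutanoic acid; 3 (R)-4-benzyloxazolidin-2-one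
Product: 5 (R)-4-benzyl-3-(4,4-dimethoxybutanoyl)oxazolidin-2-one, via mixed pivalic anhydride 4 (not isolated)
Conditions: t-BuCOCl, Et3N, THF, −20 °C; then 3, LiCl, −20 °C → rt
Reagents that add atoms: none
Why: N-Acylation of the oxazolidinone through a mixed anhydride with LiCl/Et3N activation; no acid chloride or HCl is generated next to the acetal, and attack occurs at the less hindered carbonyl of the anhydride.

Step 3
Reactants: 6 3-methylbut-3-en-1-ol
Product: 7 3-methylbut-3-enal
Conditions: Dess–Martin periodinane, CH2Cl2, 0 °C → rt; cold aq. NaHCO3 wash; dried solution used at once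
Reagents that add atoms: none
Why: Dess–Martin oxidation of a primary homoallylic alcohol under nearly neutral conditions; the β,γ-unsaturated aldehyde is kept cold and in solution so that the double bond does not move into conjugation.

Step 4
Reactants: 5 (R)-4-benzyl-3-(4,4-dimethoxybutanoyl)oxazolidin-2-one; 7 3-methylbut-3-enal
Product: 10 (R)-4-benzyl-3-[(2R,3S)-2-(2,2-dimethoxyethyl)-3-hydroxy-5-methylhex-5-enoyl]oxazolidin-2-one, via dibutylboron (Z)-enolate 8 (not isolated), via boron aldolate 9 (not isolated)
Conditions: Bu2BOTf (1.1 equiv), i-Pr2NEt (1.3 equiv), CH2Cl2, 0 °C; 7, −78 → 0 °C; pH 7 buffer, MeOH, 30% H2O2, 0 °C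
Reagents that add atoms: none
Why: Evans syn-aldol reaction: the (Z)-boron enolate reacts through a closed chair transition state on the enolate face away from the benzyl group, which sets C7 (2R) and C8 (3S) together as the syn pair that becomes 7,8-trans in the ring. The amine is kept in excess over the boron triflate so that the acetal is not ionised, and the aldehyde meets the preformed enolate only at −78 °C.

Step 5
Reactants: 10 (R)-4-benzyl-3-[(2R,3S)-2-(2,2-dimethoxyethyl)-3-hydroxy-5-methylhex-5-enoyl]oxazolidin-2-one
Product: 11 (2R,3S)-2-(2,2-dimethoxyethyl)-3-hydroxy-N-methoxy-N,5-dimethylhex-5-enamide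
Conditions: MeNH(OMe)·HCl, AlMe3, CH2Cl2, −20 → 0 °C; aq. potassium sodium tartrate
Reagents that add atoms: N,O-dimethylhydroxylamine hydrochloride, CNOC.Cl
Why: Transamidation of the β-hydroxy imide with the aluminium amide of N,O-dimethylhydroxylamine (Weinreb amide formation), accelerated by the free C8 hydroxyl through a chelated aluminium alkoxide; the auxiliary is recovered and no stereocentre is touched.

Step 6
Reactants: 11 (2R,3S)-2-(2,2-dimethoxyethyl)-3-hydroxy-N-methoxy-N,5-dimethylhex-5-enamide
Product: 12 (2R,3S)-3-[(tert-butyldimethylsilyl)oxy]-2-(2,2-dimethoxyethyl)-N-methoxy-N,5-dimethylhex-5-enamide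
Conditions: TBSCl, imidazole, DMF, rt
Reagents that add atoms: tert-butyldimethylsilyl chloride, CC(C)(C)[Si](C)(C)Cl
Why: Silylation of the secondary alcohol with the silyl chloride and imidazole; the chloride is preferred to the silyl triflate because triflate/pyridine-base mixtures can cleave dimethyl acetals.

Step 7
Reactants: 12 (2R,3S)-3-[(tert-butyldimethylsilyl)oxy]-2-(2,2-dimethoxyethyl)-N-methoxy-N,5-dimethylhex-5-enamide
Product: 14 (4R,5S)-5-[(tert-butyldimethylsilyl)oxy]-4-(2,2-dimethoxyethyl)-7-methylocta-1,7-dien-3-one, via bromomagnesium hemiaminal chelate 13 (not isolated)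
Conditions: CH2=CHMgBr (3 equiv), THF, 0 °C; AcOH, −78 °C
Reagents that add atoms: vinylmagnesium bromide, C=C[Mg]Br
Why: Grignard addition to a Weinreb amide stops at the chelated tetrahedral intermediate, which releases the vinyl ketone only on quenching; the cold acetic acid quench protonates the liberated amine before it can add to the enone.

Step 8
Reactants: 14 (4R,5S)-5-[(tert-butyldimethylsilyl)oxy]-4-(2,2-dimethoxyethyl)-7-methylocta-1,7-dien-3-one
Product: 15 (5S,6R)-5-[(tert-butyldimethylsilyl)oxy]-6-(2,2-dimethoxyethyl)-3-methylcyclohex-2-en-1-one
Conditions: second-generation Grubbs catalyst RuCl2(=CHPh)(H2IMes)(PCy3) (5 mol %), CH2Cl2 (0.01 M), 40 °C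
Reagents that add atoms: none
Why: Ring-closing metathesis of a vinyl ketone with a 1,1-disubstituted alkene closes the six-membered trisubstituted enone (C5=C10) with loss of ethene; the neutral conditions leave the β-silyloxy ketone and the C7 centre untouched.

Step 9
Reactants: 16 ethyl 1-bromocyclobutane-1-carboxylate
Product: 17 cyclobut-1-ene-1-carboxylic acid
Conditions: KOH (powder, 3.5 equiv), toluene, reflux; cold aq. HCl
Reagents that add atoms: potassium hydroxide, [K+].[OH-]
Why: E2 dehydrobromination of the α-bromo ester with saponification in the same operation; the double bond can only form inside the ring and in conjugation with the carboxylate.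

Step 10
Reactants: 17 cyclobut-1-ene-1-carboxylic acid
Product: 18 methyl cyclobut-1-ene-1-carboxylate
Conditions: MeI, K2CO3, DMF, 0 °C → rt, dark; distilled and stored cold
Reagents that add atoms: iodomethane, CI
Why: O-Alkylation of the carboxylate under mild base; this avoids acid-catalysed esterification, which would polymerise the strained acrylate.

Step 11
Reactants: 15 (5S,6R)-5-[(tert-butyldimethylsilyl)oxy]-6-(2,2-dimethoxyethyl)-3-methylcyclohex-2-en-1-one; 18 methyl cyclobut-1-ene-1-carboxylate
Product: 19 methyl 9-[(tert-butyldimethylsilyl)oxy]-8-(2,2-dimethoxyethyl)-1-methyl-7-oxotricyclo[4.4.0.0(2,5)]decane-5-carboxylate (cis-anti-cis head-to-head photoadduct; cyclobutane on the face of the silyloxy group; germacrane numbering: ester on C4, methyl on C10, ketone C6)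
Conditions: hν (medium-pressure mercury lamp, uranium-glass filter, λ > 340 nm), 18 (5 equiv), CH2Cl2, −20 °C; chromatographic separation from the facial isomer
Reagents that add atoms: none
Why: Enone–alkene (2+2) photocycloaddition through the triplet enone: bonding of C10 to the unsubstituted cyclobutene carbon C1 gives the 1,4-diradical stabilised by the ketone at C5 and the ester at C4, which explains the head-to-head sense, and closure gives both ring fusions cis with the outer rings anti. C1, C4, C5 and C10 are thus set relative to each other by the mode of addition and relative to C7/C8 only by the face of the enone, which the trans-disposed substituents do not bias strongly. The isomer with the cyclobutane syn to the C8 silyloxy group is taken on because only in it do the later lactone and the diene geometry match the target.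

Step 12
Reactants: 19 methyl 9-[(tert-butyldimethylsilyl)oxy]-8-(2,2-dimethoxyethyl)-1-methyl-7-oxotricyclo[4.4.0.0(2,5)]decane-5-carboxylate
Product: 21 9-[(tert-butyldimethylsilyl)oxy]-8-(2,2-dimethoxyethyl)-7-hydroxy-1-methyltricyclo[4.4.0.0(2,5)]decane-5-carboxylic acid 5,7-lactone (germacrane numbering: γ-lactone from C15 to O6; O6 cis to C4 and trans to the C7 side chain), via hydroxy ester 20 (not isolated)
Conditions: NaBH4, MeOH, −10 °C → rt (cat. K2CO3 if lactonisation lags)
Reagents that add atoms: none
Why: Hydride reduction of the cyclohexanone from the face away from the ester-bearing quaternary C4, which with its ester lies over the carbonyl; the alkoxide, cis to C15, closes the γ-lactone with loss of methanol. The new C6 centre (6α-O, trans to C11, cis to O8) is thus set by the convex-face attack and confirmed by the ring closure, since the epimeric alcohol cannot lactonise.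

Step 13
Reactants: 21 9-[(tert-butyldimethylsilyl)oxy]-8-(2,2-dimethoxyethyl)-7-hydroxy-1-methyltricyclo[4.4.0.0(2,5)]decane-5-carboxylic acid 5,7-lactone
Product: 22 8α-TBSO-12,12-dimethoxy-13-norgermacra-1(10),4-dien-15,6α-olide (ring-cis C1=C10; ring-trans C4=C5 as the butenolide double bond)
Conditions: flash vacuum thermolysis: sublimed at 160–180 °C and 10^-3 mbar through a base-washed quartz tube at 480–520 °C (contact time about 10 ms), cold trap −196 °C
Reagents that add atoms: none
Why: Heating should first break the central C1–C4 bond shared by the two four-membered rings, which releases the strain of both and gives a chair-like cyclohexane-1,4-diyl whose C4 radical is stabilised by the lactone carbonyl; β-scission of C5–C10 then forms C1=C10 and C4=C5, so that overall the step is a formal σ2s+σ2a cycloreversion. The closest known reaction type is the thermal cycloreversion of enone–cyclobutene photoadducts, and of the lactones obtained by reducing them, to cis,trans-cyclodeca-1,5-dienes. The ten-membered ring is not closed end to end but by ring expansion: the four- and six-membered rings merge when their common bond C5–C10 is cut. No stereocentre is formed; C6, C7 and C8 pass through unchanged and C1, C4, C5 and C10 become sp2. Because the cyclohexane is cis-fused to the cyclobutane, C6 and C9 sit one equatorial and one axial on the diyl, which translates into one trans and one cis double bond. The γ-lactone holds C15 and C6 on the same side of C4–C5, so C4=C5 can only emerge as the butenolide double bond, which is the ring-trans one, and C1=C10 is left as the cis bond; in the facial isomer used, the C7 and C8 substituents are equatorial in this same conformer, so ring conformation and tether point the same way. The step also needs C5–C10 scission to win over C2–C3 scission and over a later Cope rearrangement, both of which lead to a divinylcyclohexane; C5–C10 is the weaker bond (quaternary C10, conjugation developing with the lactone), and a short contact time at high temperature with trapping at −196 °C favours the loose fragmentation over the ordered Cope transition state. With no ketone left, the C8 silyloxy group and the C7 centre are not exposed to elimination or epimerisation in the hot zone.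

Step 14
Reactants: 22 8α-TBSO-12,12-dimethoxy-13-norgermacra-1(10),4-dien-15,6α-olide
Product: 23 8α-TBSO-12,12-dimethoxy-13-norgermacra-1(10),4-diene-6α,15-diol
Conditions: i-Bu2AlH (4 equiv), CH2Cl2, −78 → 0 °C; aq. potassium sodium tartrate
Reagents that add atoms: none
Why: 1,2-Reduction of the butenolide through its lactol to the (Z)-ene-1,4-diol; acetal, silyl ether and both alkene geometries are inert to the hydride, and C6 keeps its configuration because only the acyl C–O bond is cleaved.

Step 15
Reactants: 23 8α-TBSO-12,12-dimethoxy-13-norgermacra-1(10),4-diene-6α,15-diol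
Product: 24 8α-TBSO-15-TBDPSO-12,12-dimethoxy-13-norgermacra-1(10),4-dien-6α-ol
Conditions: TBDPSCl (1.05 equiv), imidazole, CH2Cl2, 0 °C
Reagents that add atoms: tert-butyl(chloro)diphenylsilane, CC(C)(C)[Si](Cl)(c1ccccc1)c1ccccc1
Why: Selective silylation of the primary allylic hydroxyl over the hindered secondary one; the diphenylsilyl group is chosen because it outlasts both the acetal hydrolysis and the later removal of the C8 TBS group.

Step 16
Reactants: 24 8α-TBSO-15-TBDPSO-12,12-dimethoxy-13-norgermacra-1(10),4-dien-6α-ol
Product: 25 8α-TBSO-15-TBDPSO-13-norgermacra-1(10),4-dien-12,6α-olactol (12-hydroxy-6α,12-epoxide; both anomers)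
Conditions: pyridinium p-toluenesulfonate (0.2 equiv), acetone/H2O (5:1), rt
Reagents that add atoms: water, O
Why: Mild acid-catalysed acetal hydrolysis; the C6 hydroxyl captures C12 to give the five-membered lactol, and because O8 is silylated only the 6,12-ring can form. The weak acid is meant to keep the 1,5-diene from transannular cyclisation.

Step 17
Reactants: 25 8α-TBSO-15-TBDPSO-13-norgermacra-1(10),4-dien-12,6α-olactol
Product: 26 8α-TBSO-15-TBDPSO-13-norgermacra-1(10),4-dien-12,6α-olide
Conditions: Pr4N[RuO4] (5 mol %), N-methylmorpholine N-oxide, CH2Cl2, rt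
Reagents that add atoms: none
Why: Ley oxidation of a lactol to the lactone under neutral conditions at room temperature; trisubstituted alkenes and silyl ethers are not affected and no heating is needed, which matters for the Cope-prone diene.

Step 18
Reactants: 26 8α-TBSO-15-TBDPSO-13-norgermacra-1(10),4-dien-12,6α-olide
Product: 30 8α-TBSO-15-TBDPSO-germacra-1(10),4,11(13)-trien-12,6α-olide, via lithium enolate 27 (not isolated), via Mannich base 28 (not isolated), via trimethylammonium iodide 29 (not isolated)
Conditions: i-Pr2NLi, THF, −78 °C; CH2=NMe2+ I−, −78 → 0 °C; MeI, CH2Cl2, rt; aq. NaHCO3, rt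
Reagents that add atoms: N,N-dimethylmethyleneiminium iodide (Eschenmoser's salt), C=[N+](C)C.[I-]
Why: α-Methylenation of a γ-lactone: Mannich reaction of the lithium enolate with Eschenmoser's salt, N-methylation and base-induced elimination of trimethylamine. C11 is the only acidic position and ends sp2, so no stereocentre is at stake, and the mild final base avoids migration of the double bond into the ring.

Step 19
Reactants: 30 8α-TBSO-15-TBDPSO-germacra-1(10),4,11(13)-trien-12,6α-olide
Product: 31 8α-hydroxy-15-TBDPSO-germacra-1(10),4,11(13)-trien-12,6α-olide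
Conditions: HF·pyridine, pyridine, THF, 0 °C → rt, monitored
Reagents that add atoms: none
Why: Under buffered acidic fluoride a TBS ether is cleaved much faster than a TBDPS ether, which should outweigh the secondary-versus-primary handicap; the conditions are non-basic, so the enoate is not attacked and the lactone has no alkoxide to migrate to.

Step 20
Reactants: 32 methyl (S)-3-hydroxy-2-methylpropanoate
Product: 33 methyl (S)-3-[(tert-butyldimethylsilyl)oxy]-2-methylpropanoate
Conditions: TBSCl, imidazole, CH2Cl2, rt
Reagents that add atoms: tert-butyldimethylsilyl chloride, CC(C)(C)[Si](C)(C)Cl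
Why: Standard silylation of a primary alcohol; the α-stereocentre is not involved.

Step 21
Reactants: 33 methyl (S)-3-[(tert-butyldimethylsilyl)oxy]-2-methylpropanoate
Product: 34 (S)-3-[(tert-butyldimethylsilyl)oxy]-2-methylpropanoic acid
Conditions: LiOH·H2O, THF/MeOH/H2O, 0 °C → rt; cold 1 M HCl to pH 4
Reagents that add atoms: lithium hydroxide, [Li+].[OH-]
Why: Saponification at low temperature; hydroxide attacks the ester carbonyl faster than it removes the α-proton, so the (S)-centre should be kept and the silyloxy group is a poor leaving group for β-elimination.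

Step 22
Reactants: 34 (S)-3-[(tert-butyldimethylsilyl)oxy]-2-methylpropanoic acid; 31 8α-hydroxy-15-TBDPSO-germacra-1(10),4,11(13)-trien-12,6α-olide
Product: 36 8α-[(S)-3-TBSO-2-methylpropanoyloxy]-15-TBDPSO-germacra-1(10),4,11(13)-trien-12,6α-olide, via mixed trichlorobenzoic anhydride 35 (not isolated)
Conditions: 2,4,6-Cl3C6H2COCl, Et3N, toluene, rt; then 31, DMAP, rt
Reagents that add atoms: none
Why: Yamaguchi esterification through the mixed anhydride and its acylpyridinium ion, which suits a hindered secondary alcohol; the alcohol is acylated with retention at C8, and the weak amine bases should neither move the lactone to O8 nor epimerise the α-centre of the acid.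

Step 23
Reactants: 36 8α-[(S)-3-TBSO-2-methylpropanoyloxy]-15-TBDPSO-germacra-1(10),4,11(13)-trien-12,6α-olide
Product: 37 8α-[(S)-3-hydroxy-2-methylpropanoyloxy]-15-hydroxygermacra-1(10),4,11(13)-trien-12,6α-olide (target; 6R,7R,8S)
Conditions: HF·pyridine, THF, 0 °C → rt
Reagents that add atoms: none
Why: Cleavage of both primary silyl ethers by acidic fluoride; without base there should be no conjugate addition to the α-methylene lactone, no β-elimination in the hydroxy ester and no acyl or lactone migration.

## Compound list

1 | methyl 4,4-dimethoxybutanoate | COC(=O)CCC(OC)OC | starting material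
2 | 4,4-dimethoxybutanoic acid | OC(=O)CCC(OC)OC | intermediate
3 | (R)-4-benzyloxazolidin-2-one | O=C1N[C@H](Cc2ccccc2)CO1 | starting material
4 | 4,4-dimethoxybutanoic pivalic anhydride | CC(C)(C)C(=O)OC(=O)CCC(OC)OC | intermediate
5 | (R)-4-benzyl-3-(4,4-dimethoxybutanoyl)oxazolidin-2-one | COC(OC)CCC(=O)N1[C@H](Cc2ccccc2)COC1=O | intermediate
6 | 3-methylbut-3-en-1-ol | C=C(C)CCO | starting material
7 | 3-methylbut-3-enal | C=C(C)CC=O | intermediate
8 | dibutylboron (Z)-enolate of 5 | CCCCB(CCCC)O/C(=C\CC(OC)OC)N1[C@H](Cc2ccccc2)COC1=O | intermediate
9 | dibutylboron aldolate of 10 | C=C(C)C[C@H](OB(CCCC)CCCC)[C@@H](CC(OC)OC)C(=O)N1[C@H](Cc2ccccc2)COC1=O | intermediate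
10 | (R)-4-benzyl-3-[(2R,3S)-2-(2,2-dimethoxyethyl)-3-hydroxy-5-methylhex-5-enoyl]oxazolidin-2-one | C=C(C)C[C@H](O)[C@@H](CC(OC)OC)C(=O)N1[C@H](Cc2ccccc2)COC1=O | intermediate
11 | (2R,3S)-2-(2,2-dimethoxyethyl)-3-hydroxy-N-methoxy-N,5-dimethylhex-5-enamide | C=C(C)C[C@H](O)[C@@H](CC(OC)OC)C(=O)N(C)OC | intermediate
12 | (2R,3S)-3-[(tert-butyldimethylsilyl)oxy]-2-(2,2-dimethoxyethyl)-N-methoxy-N,5-dimethylhex-5-enamide | C=C(C)C[C@H](O[Si](C)(C)C(C)(C)C)[C@@H](CC(OC)OC)C(=O)N(C)OC | intermediate
13 | bromomagnesium hemiaminal chelate from 12 and the vinyl Grignard reagent (new carbinol centre undefined) | C=C(C)C[C@H](O[Si](C)(C)C(C)(C)C)[C@@H](CC(OC)OC)C(O[Mg]Br)(C=C)N(C)OC | intermediate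
14 | (4R,5S)-5-[(tert-butyldimethylsilyl)oxy]-4-(2,2-dimethoxyethyl)-7-methylocta-1,7-dien-3-one | C=C(C)C[C@H](O[Si](C)(C)C(C)(C)C)[C@@H](CC(OC)OC)C(=O)C=C | intermediate
15 | (5S,6R)-5-[(tert-butyldimethylsilyl)oxy]-6-(2,2-dimethoxyethyl)-3-methylcyclohex-2-en-1-one | O=C1C=C(C)C[C@H](O[Si](C)(C)C(C)(C)C)[C@H]1CC(OC)OC | intermediate
16 | ethyl 1-bromocyclobutane-1-carboxylate | CCOC(=O)C1(Br)CCC1 | starting material
17 | cyclobut-1-ene-1-carboxylic acid | OC(=O)C1=CCC1 | intermediate
18 | methyl cyclobut-1-ene-1-carboxylate | COC(=O)C1=CCC1 | intermediate
19 | methyl 9-TBSO-8-(2,2-dimethoxyethyl)-1-methyl-7-oxotricyclo[4.4.0.0(2,5)]decane-5-carboxylate, cis-anti-cis, head-to-head, cyclobutane syn to the silyloxy group | COC(=O)[C@]12CC[C@H]1[C@]1(C)C[C@H](O[Si](C)(C)C(C)(C)C)[C@@H](CC(OC)OC)C(=O)[C@@H]12 | intermediate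
20 | methyl 9-TBSO-8-(2,2-dimethoxyethyl)-7-hydroxy-1-methyltricyclo[4.4.0.0(2,5)]decane-5-carboxylate, hydroxyl cis to the ester-bearing carbon | COC(=O)[C@]12CC[C@H]1[C@]1(C)C[C@H](O[Si](C)(C)C(C)(C)C)[C@@H](CC(OC)OC)[C@H](O)[C@@H]12 | intermediate
21 | 9-TBSO-8-(2,2-dimethoxyethyl)-7-hydroxy-1-methyltricyclo[4.4.0.0(2,5)]decane-5-carboxylic acid 5,7-lactone (γ-lactone C15 to O6) | O=C1O[C@H]2[C@H](CC(OC)OC)[C@@H](O[Si](C)(C)C(C)(C)C)C[C@@]3(C)[C@@H]4CC[C@@]14[C@@H]23 | intermediate
22 | 8α-TBSO-12,12-dimethoxy-13-norgermacra-1(10),4-dien-15,6α-olide (ring-cis C1=C10, ring-trans C4=C5) | O=C1O[C@@H]2C=C1CC/C=C(/C)C[C@H](O[Si](C)(C)C(C)(C)C)[C@H]2CC(OC)OC | intermediate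
23 | 8α-TBSO-12,12-dimethoxy-13-norgermacra-1(10),4-diene-6α,15-diol | O[C@@H]1/C=C(\CO)CC/C=C(/C)C[C@H](O[Si](C)(C)C(C)(C)C)[C@H]1CC(OC)OC | intermediate
24 | 8α-TBSO-15-TBDPSO-12,12-dimethoxy-13-norgermacra-1(10),4-dien-6α-ol | O[C@@H]1/C=C(\CO[Si](c2ccccc2)(c2ccccc2)C(C)(C)C)CC/C=C(/C)C[C@H](O[Si](C)(C)C(C)(C)C)[C@H]1CC(OC)OC | intermediate
25 | 8α-TBSO-15-TBDPSO-13-norgermacra-1(10),4-dien-12,6α-olactol (anomers) | OC1O[C@@H]2/C=C(\CO[Si](c3ccccc3)(c3ccccc3)C(C)(C)C)CC/C=C(/C)C[C@H](O[Si](C)(C)C(C)(C)C)[C@H]2C1 | intermediate
26 | 8α-TBSO-15-TBDPSO-13-norgermacra-1(10),4-dien-12,6α-olide | O=C1O[C@@H]2/C=C(\CO[Si](c3ccccc3)(c3ccccc3)C(C)(C)C)CC/C=C(/C)C[C@H](O[Si](C)(C)C(C)(C)C)[C@H]2C1 | intermediate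
27 | lithium enolate of 26 | [Li]OC=1O[C@@H]2/C=C(\CO[Si](c3ccccc3)(c3ccccc3)C(C)(C)C)CC/C=C(/C)C[C@H](O[Si](C)(C)C(C)(C)C)[C@H]2C=1 | intermediate
28 | 13-(dimethylamino)-8α-TBSO-15-TBDPSO-germacra-1(10),4-dien-12,6α-olide (C11 epimers) | CN(C)CC1C(=O)O[C@@H]2/C=C(\CO[Si](c3ccccc3)(c3ccccc3)C(C)(C)C)CC/C=C(/C)C[C@H](O[Si](C)(C)C(C)(C)C)[C@@H]12 | intermediate
29 | trimethylammonium iodide derived from 28 | C[N+](C)(C)CC1C(=O)O[C@@H]2/C=C(\CO[Si](c3ccccc3)(c3ccccc3)C(C)(C)C)CC/C=C(/C)C[C@H](O[Si](C)(C)C(C)(C)C)[C@@H]12.[I-] | intermediate
30 | 8α-TBSO-15-TBDPSO-germacra-1(10),4,11(13)-trien-12,6α-olide | C=C1C(=O)O[C@@H]2/C=C(\CO[Si](c3ccccc3)(c3ccccc3)C(C)(C)C)CC/C=C(/C)C[C@H](O[Si](C)(C)C(C)(C)C)[C@@H]12 | intermediate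
31 | 8α-hydroxy-15-TBDPSO-germacra-1(10),4,11(13)-trien-12,6α-olide | C=C1C(=O)O[C@@H]2/C=C(\CO[Si](c3ccccc3)(c3ccccc3)C(C)(C)C)CC/C=C(/C)C[C@H](O)[C@@H]12 | intermediate
32 | methyl (S)-3-hydroxy-2-methylpropanoate | COC(=O)[C@@H](C)CO | starting material
33 | methyl (S)-3-[(tert-butyldimethylsilyl)oxy]-2-methylpropanoate | COC(=O)[C@@H](C)CO[Si](C)(C)C(C)(C)C | intermediate
34 | (S)-3-[(tert-butyldimethylsilyl)oxy]-2-methylpropanoic acid | OC(=O)[C@@H](C)CO[Si](C)(C)C(C)(C)C | intermediate
35 | (S)-3-[(tert-butyldimethylsilyl)oxy]-2-methylpropanoic 2,4,6-trichlorobenzoic anhydride | O=C(OC(=O)[C@@H](C)CO[Si](C)(C)C(C)(C)C)c1c(Cl)cc(Cl)cc1Cl | intermediate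
36 | 8α-[(S)-3-TBSO-2-methylpropanoyloxy]-15-TBDPSO-germacra-1(10),4,11(13)-trien-12,6α-olide | C=C1C(=O)O[C@@H]2/C=C(\CO[Si](c3ccccc3)(c3ccccc3)C(C)(C)C)CC/C=C(/C)C[C@H](OC(=O)[C@@H](C)CO[Si](C)(C)C(C)(C)C)[C@@H]12 | intermediate
37 | 8α-[(S)-3-hydroxy-2-methylpropanoyloxy]-15-hydroxygermacra-1(10),4,11(13)-trien-12,6α-olide, (6R,7R,8S) | C=C1C(=O)O[C@@H]2/C=C(\CO)CC/C=C(/C)C[C@H](OC(=O)[C@@H](C)CO)[C@@H]12 | target

## Step count and least certain steps

Total: 23 steps. Longest linear sequence: 18 steps (1, 2, 4–8, 11–19, 22, 23).

**Step 13 (key step).** The likeliest failure is diversion to a divinylcyclohexane skeleton, either by scission of the outer cyclobutane bond C2–C3 instead of C5–C10 at the diyl stage or by Cope rearrangement of the diene once formed. A second concern is charring or loss of the acetal in the inlet, because the substrate is heavy for vacuum sublimation.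
Fallback: change the order of reduction and fragmentation. The fallback sets out from 19, which is thermolysed under the same flash conditions to methyl (ring-cis 1(10), ring-trans 4)-8α-TBSO-12,12-dimethoxy-6-oxo-13-norgermacra-1(10),4-dien-15-oate F1. There C4=C5 is conjugated with both the ketone and the ester, conjugation that a Cope rearrangement would partly give up, and the position of the trans bond rests on the equatorial C7 and C8 substituents of this facial isomer. Reduction of ketone and ester with excess i-Bu2AlH (−78 → 0 °C) would then return to the route at 23, provided hydride adds to C6 from the β face.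

**Step 11.** The cycloaddition may show poor or reversed facial selectivity (the cyclobutene may prefer the enone face away from the silyloxy group). Some head-to-tail addition and secondary α-cleavage of the adduct ketone on over-irradiation are further risks.
Fallback: make the other facial isomer productive by inverting C6 later. The fallback sets out from 15 and 18 and takes the facial isomer of the photoadduct F2 through the same operations:
- NaBH4 reduction with lactonisation gives the tricyclic lactone F3, in which O6 is now on the face of the C7 side chain.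
- Flash thermolysis gives the 6β,15-olide F4; the lactone again dictates a ring-trans C4=C5, although the six-membered ring is less comfortable in the required conformer.
- i-Bu2AlH gives the 6β,15-diol F5, and TBDPSCl gives the 15-silyl ether of the 6β-alcohol F6.
- Mitsunobu inversion (4-nitrobenzoic acid, PPh3, diisopropyl azodicarboxylate) gives the 6α-(4-nitrobenzoate) F7.
- Methanolysis (K2CO3, MeOH) returns to the route at 24.

**Step 12.** Hydride may be delivered from the cyclobutane face, since the C10 methyl hinders the other face. That gives the C6 epimer whose hydroxyl is trans to C15 and cannot lactonise.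
Fallback: close the lactone with inversion instead of retention. The fallback sets out from 19, through its non-lactonising reduction product, the 7-epi hydroxy ester F8. Hydrolysis with Me3SnOH (ClCH2CH2Cl, 70 °C) gives the hydroxy acid F9, and an intramolecular Mitsunobu lactonisation (PPh3, diisopropyl azodicarboxylate) inverts C6 and returns to the route at 21.

**Step 19.** The primary TBDPS ether may be lost together with the hindered secondary TBS ether, or cleavage at C8 may be so slow that acid-induced transannular cyclisation of the diene sets in.
Fallback: global deprotection and selective reprotection instead of selective deprotection. The fallback sets out from 30; both ring silyl groups are removed (HF·pyridine, longer time, or Bu4NF/AcOH) to give 8α,15-dihydroxygermacra-1(10),4,11(13)-trien-12,6α-olide F10. Only the primary allylic hydroxyl is then silylated again (TBDPSCl, imidazole, CH2Cl2, −20 °C), which returns to the route at 31.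

## Further compounds

F1 | step 13 | methyl 8α-TBSO-12,12-dimethoxy-6-oxo-13-norgermacra-1(10),4-dien-15-oate (ring-cis C1=C10, ring-trans C4=C5) | O=C1/C=C(\C(=O)OC)CC/C=C(/C)C[C@H](O[Si](C)(C)C(C)(C)C)[C@H]1CC(OC)OC
F2 | step 11 | facial isomer of 19 (cyclobutane anti to the silyloxy group) | COC(=O)[C@@]12CC[C@@H]1[C@@]1(C)C[C@H](O[Si](C)(C)C(C)(C)C)[C@@H](CC(OC)OC)C(=O)[C@H]12
F3 | step 11 | tricyclic 5,7-lactone derived from F2 (O6 cis to the C7 side chain) | O=C1O[C@@H]2[C@H](CC(OC)OC)[C@@H](O[Si](C)(C)C(C)(C)C)C[C@]3(C)[C@H]4CC[C@]14[C@H]23
F4 | step 11 | 8α-TBSO-12,12-dimethoxy-13-norgermacra-1(10),4-dien-15,6β-olide | O=C1O[C@H]2C=C1CC/C=C(/C)C[C@H](O[Si](C)(C)C(C)(C)C)[C@H]2CC(OC)OC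
F5 | step 11 | 8α-TBSO-12,12-dimethoxy-13-norgermacra-1(10),4-diene-6β,15-diol | O[C@H]1/C=C(\CO)CC/C=C(/C)C[C@H](O[Si](C)(C)C(C)(C)C)[C@H]1CC(OC)OC
F6 | step 11 | 8α-TBSO-15-TBDPSO-12,12-dimethoxy-13-norgermacra-1(10),4-dien-6β-ol | O[C@H]1/C=C(\CO[Si](c2ccccc2)(c2ccccc2)C(C)(C)C)CC/C=C(/C)C[C@H](O[Si](C)(C)C(C)(C)C)[C@H]1CC(OC)OC
F7 | step 11 | 6α-(4-nitrobenzoyloxy)-8α-TBSO-15-TBDPSO-12,12-dimethoxy-13-norgermacra-1(10),4-diene | O=C(O[C@@H]1/C=C(\CO[Si](c2ccccc2)(c2ccccc2)C(C)(C)C)CC/C=C(/C)C[C@H](O[Si](C)(C)C(C)(C)C)[C@H]1CC(OC)OC)c1ccc(cc1)[N+](=O)[O-]
F8 | step 12 | 7-epi hydroxy ester from 19 (hydroxyl trans to the ester-bearing carbon) | COC(=O)[C@]12CC[C@H]1[C@]1(C)C[C@H](O[Si](C)(C)C(C)(C)C)[C@@H](CC(OC)OC)[C@@H](O)[C@@H]12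
F9 | step 12 | hydroxy acid from F8 | OC(=O)[C@]12CC[C@H]1[C@]1(C)C[C@H](O[Si](C)(C)C(C)(C)C)[C@@H](CC(OC)OC)[C@@H](O)[C@@H]12
F10 | step 19 | 8α,15-dihydroxygermacra-1(10),4,11(13)-trien-12,6α-olide | C=C1C(=O)O[C@@H]2/C=C(\CO)CC/C=C(/C)C[C@H](O)[C@@H]12
A1 | alternative 1 | 6α-[(diethoxyphosphoryl)acetoxy]-7α,8α-epoxy-15-TBSO-cyclodeca-1(10),4-diene precursor | CCOP(=O)(OCC)CC(=O)O[C@@H]1/C=C(\CO[Si](C)(C)C(C)(C)C)CC/C=C(/C)C[C@@H]2O[C@H]12
A2 | alternative 1 | α-(diethoxyphosphoryl) trans-lactone with free 8α-hydroxyl | CCOP(=O)(OCC)C1C(=O)O[C@@H]2/C=C(\CO[Si](C)(C)C(C)(C)C)CC/C=C(/C)C[C@H](O)[C@@H]12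
A3 | alternative 2 | 13-membered cyclic diallyl ether (oxygen between C6 and C13; ring-trans C7=C11 assumed) | O1C/C(CO[Si](C)(C)C(C)(C)C)=C/[C@@H](OCOC)C/C(C)=C\CC/C(CO[Si](c2ccccc2)(c2ccccc2)C(C)(C)C)=C/C1
A4 | alternative 2 | cyclodeca-1(10),4-dien-6-ol with the 2-propenyl unit on C7 | O[C@@H]1/C=C(\CO[Si](c2ccccc2)(c2ccccc2)C(C)(C)C)CC/C=C(/C)C[C@H](OCOC)[C@H]1C(=C)CO[Si](C)(C)C(C)(C)C
A5 | alternative 3 | open-chain C8 aldehyde carrying the 5-substituted furan-2(5H)-one | O=CC/C(C)=C\CC/C(CO[Si](C)(C)C(C)(C)C)=C/[C@H]1OC(=O)C=C1
A6 | alternative 3 | trans-fused lactone with the C8 alcohol | O=C1O[C@@H]2/C=C(\CO[Si](C)(C)C(C)(C)C)CC/C=C(/C)C[C@H](O)[C@H]2C1
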